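- Every J charged stood afterwards as J, Q, X or E, and each E cost one D, so the gap between the charge and J + Q was X + E.

| flask | J | D | G | remark | time |
|---|---|---|---|---|---|
| Friday's | 0.0010 M | 0.13 mM | 0.10 µM | run made earlier |  |
| Sunday's | 0.0010 M | 0.30 mM | 0.10 µM | run made earlier |  |
| flask | 0.0010 M | 0.200 mM | 0.10 µM |  | 4.0 min |

| run | time / min | Q / % | J / % |
|---|---|---|---|
| Friday's | 0.250 | 28 | 64 |
| Friday's | 0.500 | 56 | 33 |
| Friday's | 1.00 | 75 | 2 |
| Friday's | 2.00 | 59 | 0 |
| Friday's | 4.00 | 51 | 0 |
| Sunday's | 0.250 | 29 | 56 |
| Sunday's | 0.500 | 55 | 26 |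
| Sunday's | 1.00 | 68 | 0 |
| Sunday's | 2.00 | 56 | 0 |
| Sunday's | 4.00 | 43 | 0 |

(readings scatter by 1.5 percentage points)

* time, not beyond 4.0 min, at which the flask holds most Q
* the amount of Q, in percent of the J charged, at that time

- reactions considered so far: J + G -> Q + G; Q <-> X; J + D -> E

- Q read highest at 1.00 min in both runs, and there the gap read 23.0 % on Friday and 32.0 % on Sunday.
- I took X as equal in the two runs at that time, so the difference in the gap was E. Sunday's D charge exceeded Friday's by 17.0 % of the J charge, which gave 52.9 % of D's charge burnt, a rough reading given the scatter.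
- In the step J + D -> E, the share of D lost per minute was proportional to J, so it shrank as J fell. Friday's J fell almost steadily, by 36.0 % and then 31.0 % per reading step, which is the zero-order behaviour of the enzyme.
- Dividing the first rate by the second removed time: the fall in ln D per J spent was proportional to J and held no D. I neglected the J taken into E, which was less than the J in Q.
- Summed over the charge, this gave my burn number, minus the logarithm of the share of D left when J is spent: 0.754. In this zero-order reckoning, with G held fixed, it is independent of D's charge and grows as the square of J's charge.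
- For the flask I reckoned E as 10.6 %. Friday's X was 16.1 %, so counting no J, I committed to Q near 73.3 % close to 1.00 min.
- The forecast differed, with an earlier 0.75 min and 77 %, holding that “Q therefore peaks sharply when J runs out”.
- The flask reached 73.0 % at 0.899 min, with 2.65 % of J still there.

    J + G → Q + G, rate k1*[J]*[G]/(1 + ([J]/Km1)) (0.140 mM, k = 1.80 × 10⁶ /M/s)
    Q ⇌ X (K = 1.20, k = 0.00660 /s)
    J + D → E (k = 29.0 /M/s)

- For the neighbouring flask with 1.70 times the J charge, the square raised the burn number to 2.18, which left 11.3 % of D's charge. That flask ended with 19 % of its D.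

All runs are calculated for an exercise.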